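The ratio of isomer of the product A to target, read at one clock time, is what I carried here, because it looked indifferent to the charge.

| flask | substrate | remark | time |
|---|---|---|---|
| oak | 0.020 M | the very flask that is asked about, followed so far |  |
| elm | 0.013 M | run made earlier |  |
| flask | 0.020 M |  | 2.5 d |

oak run (percent of the substrate charged)

| time / h | target / % | isomer of the product A / % | substrate / % |
|---|---|---|---|
| 4.00 | 7.5 | 1.8 | 33.3 |
| 10.0 | 8.1 | 4.5 | 22.7 |
| 20.0 | 8.3 | 8.5 | 17.9 |
| 30.0 | 6.5 | 10.1 | 13.7 |

elm run (percent of the substrate charged)

| time / d | target / % | isomer of the product A / % | substrate / % |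
|---|---|---|---|
| 0.625 | 8.8 | 8.1 | 23.1 |
| 1.25 | 7.7 | 12.3 | 18.2 |
| 2.08 | 7.2 | 13.2 | 14.1 |
| 2.50 | 6.8 | 12.9 | 13.0 |

(standard deviation of a reading: 0.5 percentage points)

- the analysis behind the earlier runs scatters by 0.5 percentage points, standard deviation
- a reading or a percentage of target counts all its forms, free or not
- the reaction counts as stopped when no species that holds the substrate changes by six tenths of a point or more over the second half of the time
- a reading of substrate is of its free form alone

- which holds at 2.5 d: what has brought the reaction to rest, or that it has not come to rest (it is still moving / all of the substrate has reacted / forward and back rates have come level)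
- amount of target at 2.5 d, in percent of the substrate charged
- amount of isomer of the product A at 2.5 d, in percent of the substrate charged

1. The ratio started steeply: the oak flask gave 0.240 at 4.00 h, a mean slope from the start of 0.0600 h⁻¹.

2. As far as a scatter of 0.5 percentage points lets me read it, the ratio passed one between the elm reading of 0.920 at 0.625 d and the oak reading of 1.02 at 20.0 h.

3. At 30.0 h, oak read 1.55 and elm 1.60, so despite their different charges the two stood close.

4. After that reading, the mean elm slope was 0.00999 h⁻¹, a knee in the elm curve, and I took the clock ratio, elm's isomer of the product A over target at 2.50 d, 1.90, for the oak flask at that time.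

5. I froze the oak sum of the two at its last reading, 16.6%, which split into 5.72% target and 10.9% isomer of the product A. Elm substrate fell 5.2 points over its second half, against the limit of 0.6, so I expected the oak flask to be moving still.

The forecast said it is still moving, with 5.9% target and 11.2% isomer of the product A, a sum above mine; it read the ratio as one that “points to first-order isomerisation nearing equilibrium”.

The oak flask gave: it is still moving, with 5.78% target and 10.8% isomer of the product A, a ratio of 1.87 against 1.90.

    substrate ⇌ target (K = 0.410, k = 7.70 × 10⁻⁴ min⁻¹)
    isomer of the product B ⇌ substrate (k = 4.70 × 10⁻⁴ min⁻¹)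
    target ⇌ isomer of the product A (K = 2.20, k = 0.00220 min⁻¹)
    substrate + target ⇌ idle adduct, settled at all times (K = 100 M⁻¹)
    isomer of the product A ⇌ isomer of the product B (K = 0.490, k = 6.50 × 10⁻⁴ min⁻¹)
    substrate ⇌ dormant form (K = 0.830, k = 0.00330 min⁻¹)
    2 substrate → self-condensation product (k = 0.0850 M⁻¹ min⁻¹)

The target of the oak flask stood at 5.78% in part because two steps act together: without the self-condensation it held 15.3%, and without target falling back to substrate 12.9%. The same flask read at 15 h held 8.06% target, so elm's ratio 0.920 gave 7.42% isomer of the product A, and it held 7.25%.

The numbers in the tables come from a simulation on assumed constants; the scatter is artificial.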